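(The readings are calculated for substances that don't exist; noise was put on by code.)

I began in a one-step world: D turns Q into L, D lasts, and L climbs in step with [D]·t, where [D] is the charge.

| flask | Q | D | remark | time |
|---|---|---|---|---|
| green | 0.050 M | 0.46 µM | the very flask that is asked about, followed so far |  |
| teal | 0.050 M | 0.69 µM | run made earlier |  |
| flask | 0.050 M | 0.46 µM |  | 2.5 d |

| run | time / h | L / % | Q / % |
|---|---|---|---|
| green | 5.00 | 9.9 | 89.7 |
| green | 10.0 | 12.1 | 87.0 |
| green | 15.0 | 13.8 | 86.0 |
| green | 30.0 | 16.7 | 83.0 |
| green | 60.0 | 17.7 | 80.4 |
| teal | 0.417 | 2.2 | 96.7 |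
| teal | 1.33 | 6.9 | 92.7 |
| teal | 2.00 | 7.7 | 91.7 |
| teal | 3.00 | 9.8 | 91.0 |
| teal | 5.00 | 12.2 | 89.5 |

(scatter of a reading: 0.5 percentage points)

- alder: at 2.5 d take out 90% of the L then present, then wait 5.0 d
- ash: change nothing and wait 5.0 d more
- birch: at 2.5 d add D, 100% of the amount charged, then wait 5.0 d
- maple: at 2.5 d add Q, 50.0% of the amount charged, then wait 5.0 d

- L that was removed still counts
- additions bring no volume worth counting

- L, in percent of the Q first charged, at 2.5 d
- the remedy with the largest gain of L, or "none" below 2 percentage points (alder / ash / birch / maple / none)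
- L present, with what was taken out counted in, in percent of the Q first charged, after ash
- L present, with what was taken out counted in, in percent of the Q first charged, after birch

Did Q run short in green? No. At 60.0 h Q read 80.4% against L 17.7%, so I froze [Q] and took the rate as pseudo-first-order in working D. The asked time is that same reading, so I took now as 17.7%, give or take 0.5 percentage points.

Did [D]·t still order the runs? Teal at 3.00 h had 0.900 of the [D]·t of green at 5.00 h, and it read L 9.8% against 9.9%. So I laid both runs on one curve.

What shape had that curve? Green gained 2.5 points per doubling of time up to 15.0 h, then 1.9 points, and the scatter covers that gap. Across the whole of green, from 5.00 h to 60.0 h, I read 2.2 points. I called this the doubling gain, the points of L won each time [D]·t doubles. With [Q] frozen, a steady doubling gain means a rate falling as one over time, and a second-order loss of working D gives such a fall at late times.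

At 60.0 h that rate was 1.49% of the opening rate read from teal and scaled to green's D. So I gave the old D hardly any of the opening rate, and I let fresh D in birch restart the curve. Over 5.0 d I put that restart at green's last reading plus one doubling gain, scaled by Q's 80.4%, which made 33.7% in all. Ash multiplied the time by 3.00, a gain of 3.4 points. I counted alder as ash. Maple scaled that gain with Q, to 5.6 points. My gain for birch, 16 points, stood first.

The forecast, holding that “the enzyme is essentially dead”, gave 17.7% now, 17.9% after ash, 25.5% after birch and birch as best, which differs from my figures on ash and on the size of birch.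

The flask gave 18.4% now, 21.6% after ash and 31.8% after birch, and birch led with a gain of 13 points.

    Q + D ⇌ X (K = 12.3 L mol⁻¹, k = 5560 L mol⁻¹ s⁻¹)
    X ⇌ D + L (K = 0.120 M, k = 6.66 s⁻¹)
    Q → G (k = 7.47 × 10⁻⁸ s⁻¹)
    2 D → E (k = 1350 L mol⁻¹ s⁻¹)

Between 6.00 h and 60.0 h free D fell by a factor of 9.52, from 5.40% to 0.567% of the catalyst charged, while the time grew by a factor of 10.0. The doubling gain had put ash at 3.4 points, and ash brought 3.2 points. The same flask read at 15 h lies two doublings back, so 18.4% less two doubling gains makes 14.0%, and that flask held 13.8%.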